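**Retrosynthetic overview**

1. Isospiculoic acid A ⇐ one-pot desilylation and double oxidation (alcohol to ketone, aldehyde to acid) of a bicyclic 2-silyloxy-hexahydroindene-4-carbaldehyde.
2. Both carbocycles, the cyclohexene and the cyclopentane, form together and last, in one endo intramolecular Diels–Alder reaction of an acyclic (2E,7E,9E,11E)-tetraenal (new bonds C3a–C7a and C4–C5 of the indene); no ring exists before this step.
3. Tetraenal ⇐ Wittig reaction (dienophile enal) on an aldehyde unmasked from a primary TES ether; phenyl triene ⇐ Horner–Wadsworth–Emmons, Wittig and cross-metathesis on a terminal alkene.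
4. Stereotriad ⇐ anti- and Felkin-selective pentenylation (CrCl2) of the aldehyde from methyl (R)-3-hydroxy-2-methylpropanoate, the only source of chirality.

Assumption: carbon building blocks that end up in the skeleton are numbered as starting materials and stand under Reactants; simple reagents that add atoms (silylating agents, water) are given by name and SMILES on the reagent line.

**Route**

Step 1
Reactants: 1 methyl (R)-3-hydroxy-2-methylpropanoate
Product: 2 methyl (R)-2-methyl-3-(triethylsilyloxy)propanoate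
Conditions: Et3SiCl, imidazole, CH2Cl2, 0 °C to rt
Reagents that add atoms: chlorotriethylsilane, CC[Si](Cl)(CC)CC
Why: Imidazole-promoted silylation of the primary alcohol installs a TES ether that can later be oxidised directly to the aldehyde, and the stereocentre is not touched.

Step 2
Reactants: 2 methyl (R)-2-methyl-3-(triethylsilyloxy)propanoate
Product: 3 (R)-2-methyl-3-(triethylsilyloxy)propanal
Conditions: iBu2AlH (DIBAL-H, 1.1 equiv), CH2Cl2, −78 °C; then MeOH, aq. potassium sodium tartrate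
Reagents that add atoms: none
Why: Partial ester reduction works because the aluminium hemiacetal is stable at −78 °C and gives the aldehyde only on work-up; the crude aldehyde is used at once so the α-stereocentre does not racemise.

Step 3
Reactants: 3 (R)-2-methyl-3-(triethylsilyloxy)propanal; 4 (E)-1-bromopent-2-ene
Product: 5 (2R,3R,4R)-4-ethyl-2-methyl-1-(triethylsilyloxy)hex-5-en-3-ol
Conditions: CrCl2 (3.5 equiv), THF, 0 °C to rt
Reagents that add atoms: none
Why: In this Nozaki–Hiyama pentenylation the (E)-allylchromium adds through a chair transition state (C3/C4 anti) and the α-methyl stereocentre directs Felkin–Anh attack (C2/C3 syn), expected at about 5:1 over the other isomers, which are removed by chromatography.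

Step 4
Reactants: 5 (2R,3R,4R)-4-ethyl-2-methyl-1-(triethylsilyloxy)hex-5-en-3-ol
Product: 6 (3R,4R,5R)-3-ethyl-5-methyl-4,6-bis(triethylsilyloxy)hex-1-ene
Conditions: Et3SiOTf, 2,6-lutidine, CH2Cl2, −78 °C
Reagents that add atoms: triethylsilyl trifluoromethanesulfonate, CC[Si](CC)(CC)OS(=O)(=O)C(F)(F)F
Why: The silyl triflate silylates the hindered secondary alcohol cleanly, which blocks β-elimination and retro-aldol pathways in the later aldehyde steps without changing any stereocentre.

Step 5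
Reactants: 6 (3R,4R,5R)-3-ethyl-5-methyl-4,6-bis(triethylsilyloxy)hex-1-ene; 7 2-ethylprop-2-enal (2-ethylacrolein)
Product: 8 (2E,4R,5R,6R)-2,4-diethyl-6-methyl-5,7-bis(triethylsilyloxy)hept-2-enal
Conditions: 7 (10 equiv), second-generation Hoveyda–Grubbs catalyst (10 mol%), CH2Cl2, 40 °C
Reagents that add atoms: none
Why: Olefin cross-metathesis of the terminal alkene with an excess of the non-dimerising 1,1-disubstituted enal is driven by loss of ethylene and gives the thermodynamically favoured (E)-trisubstituted enal, with the allylic stereocentre untouched.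

Step 6
Reactants: 8 (2E,4R,5R,6R)-2,4-diethyl-6-methyl-5,7-bis(triethylsilyloxy)hept-2-enal; 9 2-(triphenylphosphoranylidene)butanal
Product: 10 (2E,4E,6R,7R,8R)-2,4,6-triethyl-8-methyl-7,9-bis(triethylsilyloxy)nona-2,4-dienal
Conditions: 9 (1.3 equiv), toluene, 100 °C
Reagents that add atoms: none
Why: The Wittig reaction of the formyl-stabilised ylide gives the (E)-trisubstituted alkene, and the γ-stereocentre survives because A(1,3) strain holds its C–H bond in the plane of the enal, where it is not acidic.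

Step 7
Reactants: 10 (2E,4E,6R,7R,8R)-2,4,6-triethyl-8-methyl-7,9-bis(triethylsilyloxy)nona-2,4-dienal; 11 diethyl benzylphosphonate
Product: 12 [(1E,3E,5E,7R,8R,9R)-3,5,7-triethyl-9-methyl-8,10-bis(triethylsilyloxy)deca-1,3,5-trien-1-yl]benzene
Conditions: 11, NaH, THF, 0 °C; then 10, 0 °C to rt
Reagents that add atoms: none
Why: The Horner–Wadsworth–Emmons reaction of the benzylphosphonate anion gives the (E)-styrene reliably and completes the all-E phenyl triene.

Step 8
Reactants: 12 [(1E,3E,5E,7R,8R,9R)-3,5,7-triethyl-9-methyl-8,10-bis(triethylsilyloxy)deca-1,3,5-trien-1-yl]benzene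
Product: 13 (2S,3R,4R,5E,7E,9E)-4,6,8-triethyl-2-methyl-10-phenyl-3-(triethylsilyloxy)deca-5,7,9-trienal
Conditions: (COCl)2, DMSO, CH2Cl2, −78 to −40 °C; then Et3N, −78 to 0 °C
Reagents that add atoms: none
Why: Under Swern conditions the unhindered primary TES ether is cleaved and oxidised directly to the aldehyde while the hindered secondary TES ether stays, and the cold amine quench avoids epimerisation of the new α-stereocentre.

Step 9
Reactants: 13 (2S,3R,4R,5E,7E,9E)-4,6,8-triethyl-2-methyl-10-phenyl-3-(triethylsilyloxy)deca-5,7,9-trienal; 9 2-(triphenylphosphoranylidene)butanal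
Product: 15 (1R,2S,3R,3aS,4S,5R,7aS)-1,4,5,7-tetraethyl-3-methyl-5-[(E)-2-phenylethenyl]-2-(triethylsilyloxy)-2,3,3a,4,5,7a-hexahydro-1H-indene-4-carbaldehyde, via tetraenal 14 (not isolated)
Conditions: 9 (1.3 equiv), toluene, 90 °C; then 110 °C
Reagents that add atoms: none
Why: The Wittig reaction forms the (E)-2-ethyl enal, which undergoes an intramolecular Diels–Alder reaction through the endo-formyl, tether-exo transition state (trans ring fusion); A(1,3) strain places the C–H of both the ethyl- and the methyl-bearing allylic stereocentres in the plane of their alkenes, so both direct the cycloaddition to the same pair of faces and set the four new stereocentres, including the two adjacent quaternary carbons.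

Step 10
Reactants: 15 (1R,2S,3R,3aS,4S,5R,7aS)-1,4,5,7-tetraethyl-3-methyl-5-[(E)-2-phenylethenyl]-2-(triethylsilyloxy)-2,3,3a,4,5,7a-hexahydro-1H-indene-4-carbaldehyde
Product: 18 isospiculoic acid A, via hydroxy aldehyde 16 (not isolated), via keto aldehyde 17 (not isolated)
Conditions: CrO3, H2SO4, H2O, acetone, 0 °C to rt; then i-PrOH
Reagents that add atoms: water, O
Why: In this Jones oxidation the aqueous acid cleaves the TES ether, chromic acid oxidises the secondary alcohol to the ketone and the aldehyde hydrate to the acid, and the two α-stereocentres stay because each alkyl group is already trans to its neighbouring ring bond, the less strained arrangement.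

**Compound list**

1 | methyl (R)-3-hydroxy-2-methylpropanoate | C[C@H](CO)C(=O)OC | starting material
2 | methyl (R)-2-methyl-3-(triethylsilyloxy)propanoate | C[C@H](CO[Si](CC)(CC)CC)C(=O)OC | intermediate
3 | (R)-2-methyl-3-(triethylsilyloxy)propanal | C[C@H](CO[Si](CC)(CC)CC)C=O | intermediate
4 | (E)-1-bromopent-2-ene | CC/C=C/CBr | starting material
5 | (2R,3R,4R)-4-ethyl-2-methyl-1-(triethylsilyloxy)hex-5-en-3-ol | C=C[C@@H](CC)[C@@H](O)[C@H](C)CO[Si](CC)(CC)CC | intermediate
6 | (3R,4R,5R)-3-ethyl-5-methyl-4,6-bis(triethylsilyloxy)hex-1-ene | C=C[C@@H](CC)[C@@H](O[Si](CC)(CC)CC)[C@H](C)CO[Si](CC)(CC)CC | intermediate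
7 | 2-ethylprop-2-enal (2-ethylacrolein) | CCC(=C)C=O | starting material
8 | (2E,4R,5R,6R)-2,4-diethyl-6-methyl-5,7-bis(triethylsilyloxy)hept-2-enal | O=C/C(CC)=C/[C@@H](CC)[C@@H](O[Si](CC)(CC)CC)[C@H](C)CO[Si](CC)(CC)CC | intermediate
9 | 2-(triphenylphosphoranylidene)butanal | CCC(C=O)=P(c1ccccc1)(c1ccccc1)c1ccccc1 | starting material
10 | (2E,4E,6R,7R,8R)-2,4,6-triethyl-8-methyl-7,9-bis(triethylsilyloxy)nona-2,4-dienal | O=C/C(CC)=C/C(CC)=C/[C@@H](CC)[C@@H](O[Si](CC)(CC)CC)[C@H](C)CO[Si](CC)(CC)CC | intermediate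
11 | diethyl benzylphosphonate | CCOP(=O)(Cc1ccccc1)OCC | starting material
12 | [(1E,3E,5E,7R,8R,9R)-3,5,7-triethyl-9-methyl-8,10-bis(triethylsilyloxy)deca-1,3,5-trien-1-yl]benzene | c1ccccc1/C=C/C(CC)=C/C(CC)=C/[C@@H](CC)[C@@H](O[Si](CC)(CC)CC)[C@H](C)CO[Si](CC)(CC)CC | intermediate
13 | (2S,3R,4R,5E,7E,9E)-4,6,8-triethyl-2-methyl-10-phenyl-3-(triethylsilyloxy)deca-5,7,9-trienal | c1ccccc1/C=C/C(CC)=C/C(CC)=C/[C@@H](CC)[C@@H](O[Si](CC)(CC)CC)[C@H](C)C=O | intermediate
14 | (2E,4R,5S,6R,7E,9E,11E)-2,6,8,10-tetraethyl-4-methyl-12-phenyl-5-(triethylsilyloxy)dodeca-2,7,9,11-tetraenal | c1ccccc1/C=C/C(CC)=C/C(CC)=C/[C@@H](CC)[C@@H](O[Si](CC)(CC)CC)[C@H](C)/C=C(CC)/C=O | intermediate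
15 | (1R,2S,3R,3aS,4S,5R,7aS)-1,4,5,7-tetraethyl-3-methyl-5-[(E)-2-phenylethenyl]-2-(triethylsilyloxy)-2,3,3a,4,5,7a-hexahydro-1H-indene-4-carbaldehyde | CCC1=C[C@](/C=C/c2ccccc2)(CC)[C@@](CC)(C=O)[C@H]2[C@H]1[C@@H](CC)[C@@H](O[Si](CC)(CC)CC)[C@@H]2C | intermediate
16 | (1R,2S,3R,3aS,4S,5R,7aS)-1,4,5,7-tetraethyl-2-hydroxy-3-methyl-5-[(E)-2-phenylethenyl]-2,3,3a,4,5,7a-hexahydro-1H-indene-4-carbaldehyde | CCC1=C[C@](/C=C/c2ccccc2)(CC)[C@@](CC)(C=O)[C@H]2[C@H]1[C@@H](CC)[C@@H](O)[C@@H]2C | intermediate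
17 | (1R,3R,3aS,4S,5R,7aS)-1,4,5,7-tetraethyl-3-methyl-2-oxo-5-[(E)-2-phenylethenyl]-2,3,3a,4,5,7a-hexahydro-1H-indene-4-carbaldehyde | CCC1=C[C@](/C=C/c2ccccc2)(CC)[C@@](CC)(C=O)[C@H]2[C@H]1[C@@H](CC)C(=O)[C@@H]2C | intermediate
18 | isospiculoic acid A, (1R,3R,3aS,4S,5R,7aS)-1,4,5,7-tetraethyl-3-methyl-2-oxo-5-[(E)-2-phenylethenyl]-2,3,3a,4,5,7a-hexahydro-1H-indene-4-carboxylic acid | CCC1=C[C@](/C=C/c2ccccc2)(CC)[C@@](CC)(C(=O)O)[C@H]2[C@H]1[C@@H](CC)C(=O)[C@@H]2C | target

**Step count and risks**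

Total step count: 10. Longest linear sequence: 10 steps, from 1 to 18.

The three steps most likely to fail:

Step 5 (cross-metathesis of an alkene with an ethyl-branched allylic carbon and a 1,1-disubstituted enal; low conversion is the risk). The fallback sets out from 6 and comes back to the route at 8. Oxidative cleavage of the vinyl group (OsO4 cat., NaIO4, 2,6-lutidine, dioxane/H2O) gives the aldehyde (2S,3S,4R)-2-ethyl-4-methyl-3,5-bis(triethylsilyloxy)pentanal F1. A Wittig reaction of F1 with ylide 9 in toluene at 90 °C then gives enal 8 by carbonyl olefination in place of metathesis.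

Step 9 (the hot Wittig reaction may epimerise or eliminate the β-silyloxy aldehyde, and the cycloaddition that builds two adjacent quaternary carbons may need activation). The fallback sets out from 13 and comes back at 15, through 14. A Wittig reaction with ethyl 2-(triphenylphosphoranylidene)butanoate in CH2Cl2 at rt gives the ester ethyl (2E,4R,5S,6R,7E,9E,11E)-2,6,8,10-tetraethyl-4-methyl-12-phenyl-5-(triethylsilyloxy)dodeca-2,7,9,11-tetraenoate F2. Reduction with iBu2AlH at −78 °C gives the allylic alcohol (2E,4R,5S,6R,7E,9E,11E)-2,6,8,10-tetraethyl-4-methyl-12-phenyl-5-(triethylsilyloxy)dodeca-2,7,9,11-tetraen-1-ol F3. Oxidation with MnO2 in CH2Cl2 at rt unmasks tetraenal 14, which is then cyclised on its own, thermally or with Me2AlCl at −40 °C, to 15.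

Step 10 (one-pot desilylation and double oxidation; the neopentyl aldehyde may oxidise slowly and the acidic medium may harm the alkenes). The fallback sets out from 15 and comes back at 18. Chlorite oxidation (NaClO2, NaH2PO4, 2-methyl-2-butene, t-BuOH/H2O) gives the acid (1R,2S,3R,3aS,4S,5R,7aS)-1,4,5,7-tetraethyl-3-methyl-5-[(E)-2-phenylethenyl]-2-(triethylsilyloxy)-2,3,3a,4,5,7a-hexahydro-1H-indene-4-carboxylic acid F4. HF·pyridine in THF gives the hydroxy acid (1R,2S,3R,3aS,4S,5R,7aS)-1,4,5,7-tetraethyl-2-hydroxy-3-methyl-5-[(E)-2-phenylethenyl]-2,3,3a,4,5,7a-hexahydro-1H-indene-4-carboxylic acid F5. Dess–Martin periodinane in CH2Cl2 then gives 18.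

**Further compounds**

F1 | step 5 | (2S,3S,4R)-2-ethyl-4-methyl-3,5-bis(triethylsilyloxy)pentanal | O=C[C@@H](CC)[C@@H](O[Si](CC)(CC)CC)[C@H](C)CO[Si](CC)(CC)CC
F2 | step 9 | ethyl (2E,4R,5S,6R,7E,9E,11E)-2,6,8,10-tetraethyl-4-methyl-12-phenyl-5-(triethylsilyloxy)dodeca-2,7,9,11-tetraenoate | c1ccccc1/C=C/C(CC)=C/C(CC)=C/[C@@H](CC)[C@@H](O[Si](CC)(CC)CC)[C@H](C)/C=C(CC)/C(=O)OCC
F3 | step 9 | (2E,4R,5S,6R,7E,9E,11E)-2,6,8,10-tetraethyl-4-methyl-12-phenyl-5-(triethylsilyloxy)dodeca-2,7,9,11-tetraen-1-ol | c1ccccc1/C=C/C(CC)=C/C(CC)=C/[C@@H](CC)[C@@H](O[Si](CC)(CC)CC)[C@H](C)/C=C(CC)/CO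
F4 | step 10 | (1R,2S,3R,3aS,4S,5R,7aS)-1,4,5,7-tetraethyl-3-methyl-5-[(E)-2-phenylethenyl]-2-(triethylsilyloxy)-2,3,3a,4,5,7a-hexahydro-1H-indene-4-carboxylic acid | CCC1=C[C@](/C=C/c2ccccc2)(CC)[C@@](CC)(C(=O)O)[C@H]2[C@H]1[C@@H](CC)[C@@H](O[Si](CC)(CC)CC)[C@@H]2C
F5 | step 10 | (1R,2S,3R,3aS,4S,5R,7aS)-1,4,5,7-tetraethyl-2-hydroxy-3-methyl-5-[(E)-2-phenylethenyl]-2,3,3a,4,5,7a-hexahydro-1H-indene-4-carboxylic acid | CCC1=C[C@](/C=C/c2ccccc2)(CC)[C@@](CC)(C(=O)O)[C@H]2[C@H]1[C@@H](CC)[C@@H](O)[C@@H]2C
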